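The 2,3-dimethyl-1,4-diarylbutane is traced back to a trans-3,4-disubstituted butyrolactone. The chain C9–C8–C8'–C9' corresponds to C2–C3–C4–C5 of a butenolide, so the vicinal methine stereocentres C8 and C8', each carrying a methyl group and an arylmethyl arm (C7 to ring A, C7' to ring B), become the lactone α- and β-carbons. One pot joins the lithiated ring B aryl dithiane to C4 of enantiopure (5R)-5-menthyloxy-2(5H)-furanone and then the ring A benzyl bromide to the resulting enolate, fixing both centres trans under control of the acetal carbon. The precursors are this crystalline acetal and two benzyl-protected aryl fragments. Reduction of both lactone termini to methyl groups then erases the auxiliary.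

Key step: step 8

Remark on the chemistry: ring A is the 3,4-dihydroxy-5-methoxyphenyl ring on C7 and ring B the 4-hydroxy-3,5-dimethoxyphenyl ring on C7'; the target is (8R,8'R). Anti addition to the (5R) acetal followed by trans benzylation gives the (3R,4R,5R) lactone, which maps onto (8R,8'R) once C2 and C5 have become the methyl groups C9 and C9', so the planned structures needed no correction. Because the auxiliary stays in place until step 10, a minor diastereomer from the key step can be removed at the lactone stage. 3,4-Dihydroxy-5-methoxybenzaldehyde is taken as purchased.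

Step 1
Reactants: 1 syringaldehyde (4-hydroxy-3,5-dimethoxybenzaldehyde)
Product: 2 4-benzyloxy-3,5-dimethoxybenzaldehyde
Conditions: BnBr, K2CO3, DMF, 60 °C
Reagents that add atoms: benzyl bromide, BrCc1ccccc1
Why: Williamson O-alkylation of the only phenol, made more acidic by the para formyl group, with a reactive benzylic bromide should be clean because no other nucleophilic site is present.

Step 2
Reactants: 2 4-benzyloxy-3,5-dimethoxybenzaldehyde
Product: 3 2-(4-benzyloxy-3,5-dimethoxyphenyl)-1,3-dithiane
Conditions: propane-1,3-dithiol, BF3·OEt2 (cat.), CH2Cl2, 0 °C → rt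
Reagents that add atoms: propane-1,3-dithiol, SCCCS
Why: Lewis-acid-catalysed dithioacetalisation of an aromatic aldehyde is fast with catalytic BF3·OEt2 at 0 °C, conditions under which aryl benzyl and methyl ethers should be retained.

Step 3
Reactants: 4 3,4-dihydroxy-5-methoxybenzaldehyde (5-hydroxyvanillin)
Product: 5 3,4-bis(benzyloxy)-5-methoxybenzaldehyde
Conditions: BnBr (2.4 equiv), K2CO3, DMF, 60 °C
Reagents that add atoms: benzyl bromide, BrCc1ccccc1
Why: Double Williamson etherification of both catechol hydroxyls with excess benzyl bromide should go to completion in DMF, the aldehyde being inert to carbonate.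

Step 4
Reactants: 5 3,4-bis(benzyloxy)-5-methoxybenzaldehyde
Product: 6 [3,4-bis(benzyloxy)-5-methoxyphenyl]methanol
Conditions: NaBH4, MeOH/THF, 0 °C
Reagents that add atoms: none
Why: Borohydride reduction of an aromatic aldehyde to the benzylic alcohol is chemoselective and leaves all three ethers untouched.

Step 5
Reactants: 6 [3,4-bis(benzyloxy)-5-methoxyphenyl]methanol
Product: 7 3,4-bis(benzyloxy)-5-methoxybenzyl bromide
Conditions: PBr3 (0.4 equiv), Et2O, 0 °C; used without storage
Reagents that add atoms: phosphorus tribromide, BrP(Br)Br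
Why: PBr3 converts electron-rich benzylic alcohols into bromides through the phosphite ester and bromide displacement at low temperature, and the labile bromide is taken straight into step 8.

Step 6
Reactants: 8 furfural
Product: 10 5-hydroxy-2(5H)-furanone (racemic lactol), via furfural endoperoxide 9 (not isolated)
Conditions: O2, hν (visible), rose bengal (cat.), MeOH, 20 °C
Reagents that add atoms: dioxygen, O=O
Why: Dye-sensitised singlet-oxygen [4+2] cycloaddition across C2 and C5 of the furan gives the endoperoxide, which methanol fragments with loss of the formyl carbon as methyl formate to leave the hydroxybutenolide (furan photo-oxygenation).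

Step 7
Reactants: 10 5-hydroxy-2(5H)-furanone; 11 (1R,2S,5R)-(−)-menthol
Product: 13 (5R)-5-[(1R,2S,5R)-menthyloxy]-2(5H)-furanone, via C5-epimeric acetal 12 (not isolated)
Conditions: camphorsulfonic acid (cat.), toluene, reflux, azeotropic removal of water; crystallisation from petroleum ether, −20 °C; mother liquor re-equilibrated with the same acid and recrystallised
Reagents that add atoms: none
Why: Acid-catalysed acetalisation of the lactol with the secondary alcohol gives both C5 epimers, which interconvert through the oxocarbenium ion, while only the (5R) epimer crystallises, so repeated equilibration and crystallisation should funnel the material into the (5R) acetal and set the auxiliary stereocentre (crystallisation-driven epimer selection).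

Step 8
Reactants: 3 2-(4-benzyloxy-3,5-dimethoxyphenyl)-1,3-dithiane; 13 (5R)-5-[(1R,2S,5R)-menthyloxy]-2(5H)-furanone; 7 3,4-bis(benzyloxy)-5-methoxybenzyl bromide
Product: 16 (3R,4R,5R)-3-[3,4-bis(benzyloxy)-5-methoxybenzyl]-4-[2-(4-benzyloxy-3,5-dimethoxyphenyl)-1,3-dithian-2-yl]-5-[(1R,2S,5R)-menthyloxy]dihydrofuran-2(3H)-one, via lithiated dithiane 14 (not isolated), via lithium lactone enolate 15 (not isolated)
Conditions: n-BuLi, THF, −78 °C; then 13, −78 °C; then 7, TMEDA, −78 °C → rt
Reagents that add atoms: none
Why: n-BuLi removes the acidic C2–H of dithiane 3 to give the soft, sulfur-stabilised benzylic anion 14, which adds in Michael fashion to C4 of butenolide 13 (forming C7'–C8') to give lithium enolate 15, and this enolate is then C-benzylated at C3 by bromide 7 in an SN2 step accelerated by TMEDA (forming C7–C8). The closest known reaction type is the one-pot conjugate addition–enolate alkylation of 2-aryl-1,3-dithiane anions with 5-alkoxy-2(5H)-furanones and benzylic halides, the standard entry to trans-2,3-dibenzylbutyrolactones. No ring is formed, so no mode of closure has to be assigned. The C4 centre (C8') is controlled by the (5R) acetal carbon, whose menthyloxy group blocks one face of the flat butenolide so that 14 enters anti to it, and the C3 centre (C8) is controlled by the bulky aryl-dithianyl group just installed at C4, which sends the bromide to the opposite face of the planar enolate. The step needs 1,4- over 1,2-addition, secured by the soft, hindered nucleophile and the unhindered β-carbon, and two anti facial selectivities, secured by the rigid five-membered ring in which each substituent shields its own face, so the 3,4-trans-4,5-trans (3R,4R,5R) lactone should result. Over-alkylation is not expected because C3 of 16 is tertiary and buried between two large groups.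

Step 9
Reactants: 16 the (3R,4R,5R) dithianyl lactone
Product: 17 (3R,4R,5R)-3-[3,4-bis(benzyloxy)-5-methoxybenzyl]-4-(4-benzyloxy-3,5-dimethoxybenzyl)-5-[(1R,2S,5R)-menthyloxy]dihydrofuran-2(3H)-one
Conditions: NiCl2·6H2O, NaBH4, MeOH/THF, 0 °C → rt
Reagents that add atoms: none
Why: Nickel boride formed in situ cleaves both benzylic C–S bonds (reductive desulfurisation of a dithioacetal) without attacking aryl benzyl ethers or the three stereocentres, and any partial borohydride reduction of the acylal is harmless because step 10 takes all such material to the same diol.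

Step 10
Reactants: 17 the (3R,4R,5R) dibenzyl menthyloxy lactone
Product: 18 (2R,3R)-2-[3,4-bis(benzyloxy)-5-methoxybenzyl]-3-(4-benzyloxy-3,5-dimethoxybenzyl)butane-1,4-diol
Conditions: LiAlH4, THF, 0 °C → reflux; aqueous NaOH work-up
Reagents that add atoms: none
Why: LiAlH4 reduces the lactone carbonyl to the primary alkoxide and, after the freed hemiacetal collapses to the aldehyde with loss of menthoxide, reduces that aldehyde too, so C9 and C9' both become CH2OH while C8 and C8' are untouched (hydride reduction of a lactone acetal to a 1,4-diol).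

Step 11
Reactants: 18 the (2R,3R) 1,4-diol
Product: 19 (2R,3R)-2-[3,4-bis(benzyloxy)-5-methoxybenzyl]-3-(4-benzyloxy-3,5-dimethoxybenzyl)butane-1,4-diyl dimethanesulfonate
Conditions: MsCl, Et3N, CH2Cl2, −10 °C; cold work-up, used directly
Reagents that add atoms: methanesulfonyl chloride, CS(=O)(=O)Cl
Why: Sulfene-mediated mesylation with MsCl/Et3N is complete within minutes at low temperature, so both primary hydroxyls should be sulfonylated before a mono-mesylate can cyclise to the tetrahydrofuran (sulfonate ester formation).

Step 12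
Reactants: 19 the (2R,3R) bis-mesylate
Product: 20 1,2-bis(benzyloxy)-5-[(2R,3R)-4-(4-benzyloxy-3,5-dimethoxyphenyl)-2,3-dimethylbutyl]-3-methoxybenzene
Conditions: LiBHEt3 (excess), THF, 0 °C → rt
Reagents that add atoms: none
Why: LiBHEt3 is a strongly nucleophilic hydride that displaces primary mesylates by SN2 attack at carbon, turning both CH2OMs groups into the C9 and C9' methyl groups without touching aryl ethers or the adjacent stereocentres (hydride displacement of sulfonates).

Step 13
Reactants: 20 the (2R,3R) tris-benzyl ether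
Product: 21 Sauriol B, 5-[(2R,3R)-4-(4-hydroxy-3,5-dimethoxyphenyl)-2,3-dimethylbutyl]-3-methoxybenzene-1,2-diol
Conditions: H2 (1 atm), Pd/C, EtOAc/MeOH, rt; filtration and concentration under argon
Reagents that add atoms: none
Why: Palladium-catalysed hydrogenolysis cleaves the three benzylic C–O bonds under neutral conditions and leaves the aryl methyl ethers and the saturated stereocentres intact, with the free catechol kept under argon to avoid oxidation (benzyl ether hydrogenolysis).

Compound list
1 | syringaldehyde (4-hydroxy-3,5-dimethoxybenzaldehyde) | COc1cc(C=O)cc(OC)c1O | starting material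
2 | 4-benzyloxy-3,5-dimethoxybenzaldehyde | COc1cc(C=O)cc(OC)c1OCc1ccccc1 | intermediate
3 | 2-(4-benzyloxy-3,5-dimethoxyphenyl)-1,3-dithiane | COc1cc(C2SCCCS2)cc(OC)c1OCc1ccccc1 | intermediate
4 | 3,4-dihydroxy-5-methoxybenzaldehyde (5-hydroxyvanillin) | COc1cc(C=O)cc(O)c1O | starting material
5 | 3,4-bis(benzyloxy)-5-methoxybenzaldehyde | COc1cc(C=O)cc(OCc2ccccc2)c1OCc1ccccc1 | intermediate
6 | [3,4-bis(benzyloxy)-5-methoxyphenyl]methanol | COc1cc(CO)cc(OCc2ccccc2)c1OCc1ccccc1 | intermediate
7 | 3,4-bis(benzyloxy)-5-methoxybenzyl bromide | COc1cc(CBr)cc(OCc2ccccc2)c1OCc1ccccc1 | intermediate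
8 | furfural | O=Cc1ccco1 | starting material
9 | furfural endoperoxide, 2,3,7-trioxabicyclo[2.2.1]hept-5-ene-1-carbaldehyde (racemic) | O=CC12OOC(C=C1)O2 | intermediate
10 | 5-hydroxy-2(5H)-furanone (racemic) | OC1OC(=O)C=C1 | intermediate
11 | (1R,2S,5R)-(−)-menthol | CC(C)[C@@H]1CC[C@@H](C)C[C@H]1O | starting material
12 | (5S)-5-[(1R,2S,5R)-menthyloxy]-2(5H)-furanone (C5 epimer) | CC(C)[C@@H]1CC[C@@H](C)C[C@H]1O[C@H]1OC(=O)C=C1 | intermediate
13 | (5R)-5-[(1R,2S,5R)-menthyloxy]-2(5H)-furanone | CC(C)[C@@H]1CC[C@@H](C)C[C@H]1O[C@@H]1OC(=O)C=C1 | intermediate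
14 | 2-lithio-2-(4-benzyloxy-3,5-dimethoxyphenyl)-1,3-dithiane | [Li]C1(SCCCS1)c1cc(OC)c(OCc2ccccc2)c(OC)c1 | intermediate
15 | lithium (4R,5R)-4-[2-(4-benzyloxy-3,5-dimethoxyphenyl)-1,3-dithian-2-yl]-5-[(1R,2S,5R)-menthyloxy]-4,5-dihydrofuran-2-olate | [Li]OC1=C[C@@H](C2(SCCCS2)c2cc(OC)c(OCc3ccccc3)c(OC)c2)[C@H](O[C@@H]2C[C@H](C)CC[C@H]2C(C)C)O1 | intermediate
16 | (3R,4R,5R)-3-[3,4-bis(benzyloxy)-5-methoxybenzyl]-4-[2-(4-benzyloxy-3,5-dimethoxyphenyl)-1,3-dithian-2-yl]-5-[(1R,2S,5R)-menthyloxy]dihydrofuran-2(3H)-one | COc1cc(C[C@H]2C(=O)O[C@@H](O[C@@H]3C[C@H](C)CC[C@H]3C(C)C)[C@@H]2C2(SCCCS2)c2cc(OC)c(OCc3ccccc3)c(OC)c2)cc(OCc2ccccc2)c1OCc1ccccc1 | intermediate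
17 | (3R,4R,5R)-3-[3,4-bis(benzyloxy)-5-methoxybenzyl]-4-(4-benzyloxy-3,5-dimethoxybenzyl)-5-[(1R,2S,5R)-menthyloxy]dihydrofuran-2(3H)-one | COc1cc(C[C@H]2C(=O)O[C@@H](O[C@@H]3C[C@H](C)CC[C@H]3C(C)C)[C@@H]2Cc2cc(OC)c(OCc3ccccc3)c(OC)c2)cc(OCc2ccccc2)c1OCc1ccccc1 | intermediate
18 | (2R,3R)-2-[3,4-bis(benzyloxy)-5-methoxybenzyl]-3-(4-benzyloxy-3,5-dimethoxybenzyl)butane-1,4-diol | COc1cc(C[C@@H](CO)[C@H](CO)Cc2cc(OC)c(OCc3ccccc3)c(OC)c2)cc(OCc2ccccc2)c1OCc1ccccc1 | intermediate
19 | (2R,3R)-2-[3,4-bis(benzyloxy)-5-methoxybenzyl]-3-(4-benzyloxy-3,5-dimethoxybenzyl)butane-1,4-diyl dimethanesulfonate | COc1cc(C[C@@H](COS(C)(=O)=O)[C@H](COS(C)(=O)=O)Cc2cc(OC)c(OCc3ccccc3)c(OC)c2)cc(OCc2ccccc2)c1OCc1ccccc1 | intermediate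
20 | 1,2-bis(benzyloxy)-5-[(2R,3R)-4-(4-benzyloxy-3,5-dimethoxyphenyl)-2,3-dimethylbutyl]-3-methoxybenzene | COc1cc(C[C@@H](C)[C@H](C)Cc2cc(OC)c(OCc3ccccc3)c(OC)c2)cc(OCc2ccccc2)c1OCc1ccccc1 | intermediate
21 | Sauriol B, 5-[(2R,3R)-4-(4-hydroxy-3,5-dimethoxyphenyl)-2,3-dimethylbutyl]-3-methoxybenzene-1,2-diol | COc1cc(C[C@@H](C)[C@H](C)Cc2cc(OC)c(O)c(OC)c2)cc(O)c1O | target

Total step count: 13.
Longest linear sequence: 9 steps (steps 3, 4, 5, 8, 9, 10, 11, 12, 13, from 4 to 21).

Steps most likely to fail

Step 8. The enolate may be quenched by proton transfer or outlive the labile, electron-rich benzylic bromide before C-alkylation occurs, or trans selectivity at C3 may erode as the mixture warms. The fallback separates the two bond formations. It sets out from 13 and 3: only the conjugate addition is run (n-BuLi, THF, −78 °C) and quenched cold with aqueous NH4Cl to isolate (4R,5R)-4-[2-(4-benzyloxy-3,5-dimethoxyphenyl)-1,3-dithian-2-yl]-5-[(1R,2S,5R)-menthyloxy]dihydrofuran-2(3H)-one F1. This lactone is then enolised in a separate flask with LDA in THF at −78 °C and alkylated with freshly prepared 7 in the presence of DMPU, the C4 substituent again directing the benzyl group trans. The fallback comes back to the route at 16.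

Step 12. Hydride may attack a mesylate at sulfur instead of carbon, and the alkoxide so released would close onto the neighbouring CH2OMs to give a 3,4-disubstituted tetrahydrofuran in place of the second methyl group. The fallback avoids any alkoxide by switching to a radical pathway. It sets out from 19: Finkelstein exchange (NaI, acetone, reflux) should give 1,2-bis(benzyloxy)-5-[(2R,3R)-4-(4-benzyloxy-3,5-dimethoxyphenyl)-2,3-bis(iodomethyl)butyl]-3-methoxybenzene F2. Radical chain reduction with Bu3SnH and AIBN in toluene at 80 °C then removes both iodines and comes back to the route at 20.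

Step 9. Borohydride and methoxide may attack the acylal lactone while C–S cleavage at the congested carbon next to C4 is still incomplete, leaving material spread over several oxidation levels that is hard to purify. The fallback inverts the order of reduction and desulfurisation. It sets out from 16: LiAlH4 in THF should give (2R,3R)-2-[3,4-bis(benzyloxy)-5-methoxybenzyl]-3-[2-(4-benzyloxy-3,5-dimethoxyphenyl)-1,3-dithian-2-yl]butane-1,4-diol F3, with menthol released. Since no reducible carbonyl remains, F3 can be desulfurised with a large excess of NiCl2·6H2O/NaBH4 in EtOH/THF at reflux, and the fallback comes back to the route at 18.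

Further compounds
F1 | step 8 | (4R,5R)-4-[2-(4-benzyloxy-3,5-dimethoxyphenyl)-1,3-dithian-2-yl]-5-[(1R,2S,5R)-menthyloxy]dihydrofuran-2(3H)-one | O=C1C[C@@H](C2(SCCCS2)c2cc(OC)c(OCc3ccccc3)c(OC)c2)[C@H](O[C@@H]2C[C@H](C)CC[C@H]2C(C)C)O1
F2 | step 12 | 1,2-bis(benzyloxy)-5-[(2R,3R)-4-(4-benzyloxy-3,5-dimethoxyphenyl)-2,3-bis(iodomethyl)butyl]-3-methoxybenzene | COc1cc(C[C@@H](CI)[C@H](CI)Cc2cc(OC)c(OCc3ccccc3)c(OC)c2)cc(OCc2ccccc2)c1OCc1ccccc1
F3 | step 9 | (2R,3R)-2-[3,4-bis(benzyloxy)-5-methoxybenzyl]-3-[2-(4-benzyloxy-3,5-dimethoxyphenyl)-1,3-dithian-2-yl]butane-1,4-diol | COc1cc(C[C@@H](CO)[C@H](CO)C2(SCCCS2)c2cc(OC)c(OCc3ccccc3)c(OC)c2)cc(OCc2ccccc2)c1OCc1ccccc1
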